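**Plan**

- Ring labels: enone 1 is ring A–CO–CH=CH–ring B and enone 2 is ring C–CO–CH=CH–ring D, with ring B C3 bonded to ring C C5. C1 of rings A and C carries the carbonyl, and C1 of rings B and D carries the alkene.
- Retrosynthesis first removes the four O-acetyl groups, then cuts the two phenolic C–O bonds at C2 of ring A and C2 of ring C. Each of these hydroxyls lies ortho to an aryl ketone carbonyl, so the ketone oxygen can steer a metal to exactly these two C–H bonds; without them no ring can close to a flavanone during assembly.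
- The next cuts are the ring B C3–ring C C5 biaryl bond (Suzuki–Miyaura) and then the two enone Cα=Cβ bonds (Claisen–Schmidt), leading back to four para-hydroxylated benzene building blocks.
- Forward: two acid-catalysed condensations give two bromochalcones; one is borylated, the halves are cross-coupled, the four phenols are acetylated, both ortho C–H bonds are oxygenated in one operation, and methanolysis frees the six phenols. No ring is formed; all four benzene rings are bought.
- Stereochemistry: there is no stereocentre. Both E alkenes arise under thermodynamic control in the dehydrations and are carried through unchanged.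

Key step: step 6

Remark: aryl trifluoroacetates are taken to hydrolyse on neutral aqueous work-up while the much less electrophilic aryl acetates stay on.

**Route**

Step 1
Reactants: 1 4-hydroxyacetophenone; 2 3-bromo-4-hydroxybenzaldehyde
Product: 3 (E)-3-(3-bromo-4-hydroxyphenyl)-1-(4-hydroxyphenyl)prop-2-en-1-one (bromochalcone of rings A and B)
Conditions: dry HCl (sat.), EtOH, 0 °C to rt
Reagents that add atoms: none
Why: Acid-catalysed Claisen–Schmidt (crossed aldol) condensation, in which the enol of 1 adds to protonated 2 (no α-hydrogen) and the aldol dehydrates to the conjugated enone with the E isomer as thermodynamic product; acid is used because the free phenols stay neutral instead of forming unreactive phenoxides.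

Step 2
Reactants: 4 1-(3-bromo-4-hydroxyphenyl)ethanone; 5 4-hydroxybenzaldehyde
Product: 6 (E)-1-(3-bromo-4-hydroxyphenyl)-3-(4-hydroxyphenyl)prop-2-en-1-one (bromochalcone of rings C and D)
Conditions: dry HCl (sat.), EtOH, 0 °C to rt
Reagents that add atoms: none
Why: The same acid-catalysed Claisen–Schmidt condensation, with 4 as the only enolisable partner and 5 as the only aldehyde, should give the E enone by thermodynamically controlled dehydration.

Step 3
Reactants: 3 (E)-3-(3-bromo-4-hydroxyphenyl)-1-(4-hydroxyphenyl)prop-2-en-1-one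
Product: 7 (E)-3-[4-hydroxy-3-(4,4,5,5-tetramethyl-1,3,2-dioxaborolan-2-yl)phenyl]-1-(4-hydroxyphenyl)prop-2-en-1-one
Conditions: B2pin2, PdCl2(dppf) (5 mol %), KOAc, 1,4-dioxane, 90 °C
Reagents that add atoms: bis(pinacolato)diboron, CC1(C)OB(OC1(C)C)B1OC(C)(C)C(C)(C)O1
Why: Miyaura borylation, in which zerovalent palladium inserts into the ring B C–Br bond and acetate-assisted transmetalation with B2pin2 followed by reductive elimination gives the aryl boronate; KOAc is too weak a base to start Suzuki homocoupling or to harm the enone, and any phenol O–B bond formed in passing hydrolyses on work-up.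

Step 4
Reactants: 7 (E)-3-[4-hydroxy-3-(4,4,5,5-tetramethyl-1,3,2-dioxaborolan-2-yl)phenyl]-1-(4-hydroxyphenyl)prop-2-en-1-one; 6 (E)-1-(3-bromo-4-hydroxyphenyl)-3-(4-hydroxyphenyl)prop-2-en-1-one
Product: 8 (E)-3-{4-hydroxy-3-[2-hydroxy-5-[(E)-3-(4-hydroxyphenyl)prop-2-enoyl]phenyl]phenyl}-1-(4-hydroxyphenyl)prop-2-en-1-one (dideoxy bichalcone tetraphenol)
Conditions: Pd(OAc)2 (5 mol %), SPhos, K3PO4 (6 equiv), 1,4-dioxane/H2O, 90 °C
Reagents that add atoms: none
Why: Suzuki–Miyaura cross-coupling, in which oxidative addition into the ring C C–Br bond, transmetalation of the hydroxide-activated boronate and reductive elimination form the ring B C3–ring C C5 bond; the bulky electron-rich SPhos ligand copes with the ortho-oxygenated, phenoxide-bearing partners, and the enones, which carry no ortho hydroxyl, are inert to aqueous phosphate.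

Step 5
Reactants: 8 dideoxy bichalcone tetraphenol
Product: 9 tetraacetate of 8 (all four phenols as acetates; no oxygen ortho to either ketone)
Conditions: Ac2O, pyridine, DMAP (cat.), CH2Cl2, 0 °C to rt
Reagents that add atoms: acetic anhydride, CC(=O)OC(C)=O
Why: DMAP-catalysed O-acylation (esterification) of the four phenols, the only nucleophiles present; it lowers the electron density of all four rings and of both styrene-type alkenes ahead of the oxidation.

Step 6
Reactants: 9 tetraacetate of the dideoxy bichalcone
Product: 11 tetraacetate bearing free hydroxyls at C2 of ring A and at C2 of ring C (tetra-O-acetylrhuschalcone VI), via bis(trifluoroacetate) 10 (not isolated)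
Conditions: [RuCl2(p-cymene)]2 (10 mol %), PhI(OCOCF3)2 (2.5 equiv, in portions), CF3CO2H/(CF3CO)2O (3:1), 80 °C; then H2O/THF, pH 7 buffer, rt
Reagents that add atoms: [bis(trifluoroacetoxy)iodo]benzene, O=C(O[I](OC(=O)C(F)(F)F)c1ccccc1)C(F)(F)F
Why: Proposed new method: each ketone oxygen binds the divalent ruthenium trifluoroacetate formed from [RuCl2(p-cymene)]2, carboxylate-assisted deprotonation of the ortho C–H bond closes a five-membered ruthenacycle, PhI(OCOCF3)2 oxidises it to tetravalent ruthenium, and C–O reductive elimination releases the aryl trifluoroacetate, which (CF3CO)2O keeps capped and electron-poor until work-up. The closest known reaction type is the ketone-directed ortho C–H hydroxylation of simple aryl alkyl ketones, and of the ring-fused enone ketone of chromones and flavones, with this catalyst and oxidant; a twofold version on an open-chain bis(enone) has not been shown. No ring is closed and no stereocentre is formed, and the two E alkenes are meant to be spectators. Site selectivity is needed on ring C, where C6 is flanked by the carbonyl-bearing C1 and by ring B at C5 so that the metal should go to C2, while the two ortho positions of ring A are equivalent. One oxygenation per ketone is needed, and the ortho trifluoroacetate should secure it by twisting the carbonyl out of plane and deactivating the ring. Arene over alkene selectivity is needed, and it rests on the acetate caps of rings B and D and on the acid-bound enone, which make both C=C bonds poor partners for the electrophilic iodine reagent and the electron-poor β-carbon a poor site for electrophilic ruthenation.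

Step 7
Reactants: 11 tetra-O-acetylrhuschalcone VI
Product: 12 rhuschalcone VI
Conditions: HCl (cat., 1.25 M in MeOH), MeOH/THF, rt
Reagents that add atoms: none
Why: Acid-catalysed transesterification (methanolysis) of the four aryl acetates in a medium routinely used to unmask hydroxychalcones; at room temperature the intramolecular oxa-Michael closure of the ortho-hydroxy enones to flavanones should be slow and the E alkenes are untouched.

**Compound list**

1 | 4-hydroxyacetophenone | CC(=O)c1ccc(O)cc1 | starting material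
2 | 3-bromo-4-hydroxybenzaldehyde | O=Cc1ccc(O)c(Br)c1 | starting material
3 | (E)-3-(3-bromo-4-hydroxyphenyl)-1-(4-hydroxyphenyl)prop-2-en-1-one | O=C(/C=C/c1ccc(O)c(Br)c1)c1ccc(O)cc1 | intermediate
4 | 1-(3-bromo-4-hydroxyphenyl)ethanone | CC(=O)c1ccc(O)c(Br)c1 | starting material
5 | 4-hydroxybenzaldehyde | O=Cc1ccc(O)cc1 | starting material
6 | (E)-1-(3-bromo-4-hydroxyphenyl)-3-(4-hydroxyphenyl)prop-2-en-1-one | O=C(/C=C/c1ccc(O)cc1)c1ccc(O)c(Br)c1 | intermediate
7 | (E)-3-[4-hydroxy-3-(4,4,5,5-tetramethyl-1,3,2-dioxaborolan-2-yl)phenyl]-1-(4-hydroxyphenyl)prop-2-en-1-one | O=C(/C=C/c1ccc(O)c(B2OC(C)(C)C(C)(C)O2)c1)c1ccc(O)cc1 | intermediate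
8 | (E)-3-{4-hydroxy-3-[2-hydroxy-5-[(E)-3-(4-hydroxyphenyl)prop-2-enoyl]phenyl]phenyl}-1-(4-hydroxyphenyl)prop-2-en-1-one (dideoxy bichalcone tetraphenol) | O=C(/C=C/c1ccc(O)c(-c2cc(C(=O)/C=C/c3ccc(O)cc3)ccc2O)c1)c1ccc(O)cc1 | intermediate
9 | tetraacetate of 8 | CC(=O)Oc1ccc(C(=O)/C=C/c2ccc(OC(C)=O)c(-c3cc(C(=O)/C=C/c4ccc(OC(C)=O)cc4)ccc3OC(C)=O)c2)cc1 | intermediate
10 | tetraacetate 9 carrying trifluoroacetoxy groups at C2 of ring A and C2 of ring C | CC(=O)Oc1ccc(C(=O)/C=C/c2ccc(OC(C)=O)c(-c3cc(C(=O)/C=C/c4ccc(OC(C)=O)cc4)c(OC(=O)C(F)(F)F)cc3OC(C)=O)c2)c(OC(=O)C(F)(F)F)c1 | intermediate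
11 | tetraacetate 9 carrying free hydroxyls at C2 of ring A and C2 of ring C (tetra-O-acetylrhuschalcone VI) | CC(=O)Oc1ccc(C(=O)/C=C/c2ccc(OC(C)=O)c(-c3cc(C(=O)/C=C/c4ccc(OC(C)=O)cc4)c(O)cc3OC(C)=O)c2)c(O)c1 | intermediate
12 | rhuschalcone VI, (E)-1-(2,4-dihydroxyphenyl)-3-{3-[2,4-dihydroxy-5-[(E)-3-(4-hydroxyphenyl)prop-2-enoyl]phenyl]-4-hydroxyphenyl}prop-2-en-1-one | O=C(/C=C/c1ccc(O)c(-c2cc(C(=O)/C=C/c3ccc(O)cc3)c(O)cc2O)c1)c1ccc(O)cc1O | target

**Count**

Total steps: 7. Longest linear sequence: 6 steps (steps 1, 3, 4, 5, 6, 7).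

**Steps most likely to fail**

1. Step 6. Possible failures:
   - oxidation of the enone C=C bonds by the trivalent iodine reagent with a 1,2-aryl shift;
   - ruthenation of the β-vinyl C–H bond;
   - acid-driven Nazarov-type closure of an enone onto ring A;
   - stalling after a single oxygenation.

   Acetate lost by acyl exchange in the medium would not matter, since step 7 removes all esters anyway.

   Fallback (known chemistry), setting out from 2 and 5 and returning at 12: the ortho oxygens are bought instead of made. Commercial 2,4-dihydroxyacetophenone is capped at the para oxygen (MOMCl, K2CO3, acetone) to give 1-[2-hydroxy-4-(methoxymethoxy)phenyl]ethanone F1. Aldehyde 2 is capped likewise (MOMCl, i-Pr2NEt) to give 3-bromo-4-(methoxymethoxy)benzaldehyde F2. Base-mediated Claisen–Schmidt condensation (KOH, EtOH) should join them to (E)-3-[3-bromo-4-(methoxymethoxy)phenyl]-1-[2-hydroxy-4-(methoxymethoxy)phenyl]prop-2-en-1-one F3, and Miyaura borylation should give its pinacol boronate F4. In parallel, commercial 1-(5-bromo-2,4-dihydroxyphenyl)ethanone is mono-protected to 1-[5-bromo-2-hydroxy-4-(methoxymethoxy)phenyl]ethanone F5, and 5 is converted into 4-(methoxymethoxy)benzaldehyde F6. Their condensation should give (E)-1-[5-bromo-2-hydroxy-4-(methoxymethoxy)phenyl]-3-[4-(methoxymethoxy)phenyl]prop-2-en-1-one F7. Suzuki–Miyaura coupling of F4 with F7 should give the tetrakis(methoxymethyl) ether of rhuschalcone VI F8, and HCl in MeOH removes the four acetals to deliver 12.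

2. Step 4. Possible failures: protodeboronation of the ortho-phenoxide boronate in hot aqueous base, and slow oxidative addition into the electron-rich bromophenoxide.

   Fallback, setting out from 6 and 7 and returning at 9: the phenols are capped before the coupling. Ac2O/pyridine converts 6 into (E)-1-(4-acetoxy-3-bromophenyl)-3-(4-acetoxyphenyl)prop-2-en-1-one F9 and converts 7 into the diacetate of boronate 7 F10. Coupling under anhydrous conditions (Pd(OAc)2, SPhos, CsF, 1,4-dioxane, 90 °C) should then give 9 directly, so that step 5 is no longer needed.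

3. Step 3. Possible failures: protodebromination, O-borylation that stalls the catalyst, or premature self-coupling next to the free ortho phenol.

   Fallback, setting out from 2 (with 6 and 1 as partners) and returning at 8: the boron is installed on a simple capped aldehyde and the first enone is built last. Acetylation of 2 gives 2-bromo-4-formylphenyl acetate F11. Miyaura borylation should give 4-formyl-2-(4,4,5,5-tetramethyl-1,3,2-dioxaborolan-2-yl)phenyl acetate F12. Suzuki–Miyaura coupling with 6 in aqueous K3PO4, which also cleaves the acetate, should give 4-hydroxy-3-{2-hydroxy-5-[(E)-3-(4-hydroxyphenyl)prop-2-enoyl]phenyl}benzaldehyde F13. Acid-catalysed Claisen–Schmidt condensation of F13 with 1 (dry HCl, EtOH) should then give 8.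

**Further compounds**

F1 | step 6 | 1-[2-hydroxy-4-(methoxymethoxy)phenyl]ethanone | CC(=O)c1ccc(OCOC)cc1O
F2 | step 6 | 3-bromo-4-(methoxymethoxy)benzaldehyde | COCOc1ccc(C=O)cc1Br
F3 | step 6 | (E)-3-[3-bromo-4-(methoxymethoxy)phenyl]-1-[2-hydroxy-4-(methoxymethoxy)phenyl]prop-2-en-1-one | COCOc1ccc(C(=O)/C=C/c2ccc(OCOC)c(Br)c2)c(O)c1
F4 | step 6 | (E)-1-[2-hydroxy-4-(methoxymethoxy)phenyl]-3-[4-(methoxymethoxy)-3-(4,4,5,5-tetramethyl-1,3,2-dioxaborolan-2-yl)phenyl]prop-2-en-1-one | COCOc1ccc(C(=O)/C=C/c2ccc(OCOC)c(B3OC(C)(C)C(C)(C)O3)c2)c(O)c1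
F5 | step 6 | 1-[5-bromo-2-hydroxy-4-(methoxymethoxy)phenyl]ethanone | CC(=O)c1cc(Br)c(OCOC)cc1O
F6 | step 6 | 4-(methoxymethoxy)benzaldehyde | COCOc1ccc(C=O)cc1
F7 | step 6 | (E)-1-[5-bromo-2-hydroxy-4-(methoxymethoxy)phenyl]-3-[4-(methoxymethoxy)phenyl]prop-2-en-1-one | COCOc1ccc(/C=C/C(=O)c2cc(Br)c(OCOC)cc2O)cc1
F8 | step 6 | tetrakis(methoxymethyl) ether of rhuschalcone VI (acetals on the para oxygens of rings A, B, C and D; both ortho hydroxyls free) | COCOc1ccc(/C=C/C(=O)c2cc(-c3cc(/C=C/C(=O)c4ccc(OCOC)cc4O)ccc3OCOC)c(OCOC)cc2O)cc1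
F9 | step 4 | (E)-1-(4-acetoxy-3-bromophenyl)-3-(4-acetoxyphenyl)prop-2-en-1-one | CC(=O)Oc1ccc(/C=C/C(=O)c2ccc(OC(C)=O)c(Br)c2)cc1
F10 | step 4 | diacetate of boronate 7, (E)-1-(4-acetoxyphenyl)-3-[4-acetoxy-3-(4,4,5,5-tetramethyl-1,3,2-dioxaborolan-2-yl)phenyl]prop-2-en-1-one | CC(=O)Oc1ccc(C(=O)/C=C/c2ccc(OC(C)=O)c(B3OC(C)(C)C(C)(C)O3)c2)cc1
F11 | step 3 | 2-bromo-4-formylphenyl acetate | CC(=O)Oc1ccc(C=O)cc1Br
F12 | step 3 | 4-formyl-2-(4,4,5,5-tetramethyl-1,3,2-dioxaborolan-2-yl)phenyl acetate | CC(=O)Oc1ccc(C=O)cc1B1OC(C)(C)C(C)(C)O1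
F13 | step 3 | 4-hydroxy-3-{2-hydroxy-5-[(E)-3-(4-hydroxyphenyl)prop-2-enoyl]phenyl}benzaldehyde | O=Cc1ccc(O)c(-c2cc(C(=O)/C=C/c3ccc(O)cc3)ccc2O)c1
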